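**Retrosynthetic overview**
1. Structural feature: C2 of ring C is a single CH carbon whose only heavy-atom partners are C3, C1′ of ring B and O1. It can therefore be supplied by CH2Cl2, placed between a boron-bearing C3 and the ring B aryl group, and the boron is later exchanged for oxygen.
2. Late stage: the galloyl ester at O3′ (Steglich) and a global hydrogenolysis. Before these, ring C is closed at O1–C2 by Mitsunobu inversion; it is the only ring made, since rings A, B and the galloyl ring are bought.
3. Key disconnection: C2–C3 and C2–C1′ together, by homologating the C3 α-benzyloxy boronic ester with LiCHCl2 and displacing the chloride with the ring B aryl Grignard reagent in the same flask.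
4. C3 (C3–C4 and C3–O) comes from an earlier homologation and LiOBn displacement of the ring A benzylboronate. Its C4–C4a bond is made from the ring A aryllithium and a (bromomethyl)boronate.
5. One director on boron, (R,R)-DICHED, sets C3 and C2. The syn C2,C3-dioxygen array becomes 2,3-trans on invertive ring closure.

Key step: step 10

Assumption: (R,R)-DICHED boronic esters give the (S)-α-chloro boronic ester, the sense established for (R,R)-configured C2-symmetric diols. Flavan numbering (O1, C2, C3, C4, C4a, C8a, C1′–C6′) is used for all intermediates.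

**Step 1**
Reactants: 1 3,5-bis(benzyloxy)phenol
Product: 2 3,5-bis(benzyloxy)-2-iodophenol
Conditions: NIS (1.0 equiv), CH2Cl2, −20 °C to 0 °C, dark
Reagents that add atoms: N-iodosuccinimide, O=C1CCC(=O)N1I
Why: Electrophilic aromatic iodination: all three free ring positions are activated, but the two equivalent positions between OH and OBn are less crowded than the one between the two OBn groups, so the bulky iodine electrophile should enter ortho to the phenol and the minor isomer can be removed by chromatography.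

**Step 2**
Reactants: 2 3,5-bis(benzyloxy)-2-iodophenol
Product: 3 1-(allyloxy)-3,5-bis(benzyloxy)-2-iodobenzene
Conditions: allyl bromide, K2CO3, DMF, rt
Reagents that add atoms: allyl bromide, C=CCBr
Why: Williamson ether synthesis; an allyl ether is chosen for the future O1 because, unlike a silyl ether, it cannot shift to the neighbouring carbanion in step 4 (retro-Brook) or be stripped by the alkoxide of step 6, and it leaves later under neutral palladium catalysis.

**Step 3**
Reactants: 4 dibromomethane; 5 (1R,2R)-1,2-dicyclohexylethane-1,2-diol ((R,R)-DICHED)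
Product: 7 (4R,5R)-2-(bromomethyl)-4,5-dicyclohexyl-1,3,2-dioxaborolane, via diisopropyl (bromomethyl)boronate 6 (not isolated)
Conditions: B(OiPr)3, n-BuLi, THF, −78 °C to rt; MeSO3H, 0 °C; then 5, rt
Reagents that add atoms: triisopropyl borate, CC(C)OB(OC(C)C)OC(C)C
Why: Bromine–lithium exchange on CH2Br2 in the presence of the borate traps LiCH2Br as its ate complex, acid releases the (bromomethyl)boronic ester and the diol displaces isopropanol by transesterification, which is the standard entry to halomethyl boronic esters of chiral diols; the two stereocentres come unchanged from 5.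

**Step 4**
Reactants: 3 1-(allyloxy)-3,5-bis(benzyloxy)-2-iodobenzene; 7 (4R,5R)-2-(bromomethyl)-4,5-dicyclohexyl-1,3,2-dioxaborolane
Product: 9 (4R,5R)-2-[2-(allyloxy)-4,6-bis(benzyloxy)benzyl]-4,5-dicyclohexyl-1,3,2-dioxaborolane, via aryllithium 8 (not isolated)
Conditions: n-BuLi, THF, −78 °C, 15 min; then 7, −78 °C to rt
Reagents that add atoms: none
Why: Iodine–lithium exchange, ate-complex formation at boron and 1,2-metallate shift of the aryl group with loss of bromide (Matteson-type substitution) form C4–C4a and avoid a 2,4,6-trioxygenated benzyl halide, which would ionise and self-alkylate.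

**Step 5**
Reactants: 9 (4R,5R)-2-[2-(allyloxy)-4,6-bis(benzyloxy)benzyl]-4,5-dicyclohexyl-1,3,2-dioxaborolane; 10 dichloromethane
Product: 11 (R,R)-DICHED (1S)-2-[2-(allyloxy)-4,6-bis(benzyloxy)phenyl]-1-chloroethylboronate
Conditions: CH2Cl2, n-BuLi, THF, −100 °C; add 9; ZnCl2, −100 °C to rt; short NH4Cl/pentane work-up, used crude
Reagents that add atoms: none
Why: Matteson homologation of a benzylboronic ester: the benzylic carbon C4 migrates from boron to the carbenoid carbon as ZnCl2 removes the chloride singled out by the C2-symmetric diol, which forms C3–C4 and should set the (S)-chloride.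

**Step 6**
Reactants: 11 (R,R)-DICHED (1S)-2-[2-(allyloxy)-4,6-bis(benzyloxy)phenyl]-1-chloroethylboronate
Product: 12 (R,R)-DICHED (1R)-2-[2-(allyloxy)-4,6-bis(benzyloxy)phenyl]-1-(benzyloxy)ethylboronate
Conditions: BnOH, n-BuLi, THF, −78 °C; then 11, −78 °C to rt
Reagents that add atoms: benzyl alcohol, OCc1ccccc1
Why: The alkoxide adds to boron and the benzyloxy group migrates to carbon with inversion (second half of the Matteson sequence), turning the (S)-chloride into the (R)-benzyl ether, which has the spatial arrangement of (3S) in the flavan.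

**Step 7**
Reactants: 13 5-bromobenzene-1,2,3-triol
Product: 14 6-bromo-2,2-diphenyl-1,3-benzodioxol-4-ol
Conditions: Ph2CCl2, Ph2O, 175 °C, 30 min
Reagents that add atoms: dichlorodiphenylmethane, ClC(Cl)(c1ccccc1)c1ccccc1
Why: Ketalisation of two vicinal phenols with a gem-dichloride; only neighbouring oxygens can span the five-membered dioxole and the triol is symmetric, so a single monophenol results, and the ketal falls later in the final hydrogenolysis.

**Step 8**
Reactants: 14 6-bromo-2,2-diphenyl-1,3-benzodioxol-4-ol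
Product: 15 [(6-bromo-2,2-diphenyl-1,3-benzodioxol-4-yl)oxy]triisopropylsilane
Conditions: TIPSCl, imidazole, DMF, rt
Reagents that add atoms: chlorotriisopropylsilane, CC(C)[Si](Cl)(C(C)C)C(C)C
Why: Standard silylation of a phenol; the bulky triisopropylsilyl ether marks O3′, tolerates the Grignard reagent and the basic peroxide of step 11 better than a tert-butyldimethylsilyl ether, and is orthogonal to the allyl ether on ring A.

**Step 9**
Reactants: 15 [(6-bromo-2,2-diphenyl-1,3-benzodioxol-4-yl)oxy]triisopropylsilane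
Product: 16 {2,2-diphenyl-7-[(triisopropylsilyl)oxy]-1,3-benzodioxol-5-yl}magnesium bromide (THF solution, titrated and used directly)
Conditions: Mg turnings, I2 (crystal), THF, 45 °C
Reagents that add atoms: magnesium, [Mg]
Why: Direct magnesium insertion into an electron-rich aryl bromide (Grignard formation); the metal sits meta to the silyl ether, so no silyl migration to carbon is possible.

**Step 10**
Reactants: 12 (R,R)-DICHED (1R)-2-[2-(allyloxy)-4,6-bis(benzyloxy)phenyl]-1-(benzyloxy)ethylboronate; 10 dichloromethane; 16 {2,2-diphenyl-7-[(triisopropylsilyl)oxy]-1,3-benzodioxol-5-yl}magnesium bromide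
Product: 18 (R,R)-DICHED (1S,2S)-3-[2-(allyloxy)-4,6-bis(benzyloxy)phenyl]-2-(benzyloxy)-1-{2,2-diphenyl-7-[(triisopropylsilyl)oxy]-1,3-benzodioxol-5-yl}propylboronate, via (1S,2S)-α-chloro boronic ester 17 (not isolated)
Conditions: CH2Cl2, n-BuLi, THF, −100 °C; add 12; ZnCl2 (1.5 equiv), −100 °C to rt, 16 h; then 16 (4 equiv), −78 °C to rt, 24 h
Reagents that add atoms: none
Why: LiCHCl2 adds to boron of 12 and, on warming, ZnCl2 pulls off one of the two diastereotopic chlorides while C3 shifts from boron to the carbenoid carbon with retention, which forms C2–C3 and gives the (1S)-chloride 17; Grignard reagent 16 then adds to boron of 17 and its aryl group migrates antiperiplanar to the remaining chloride, which forms C2–C1′ with inversion at C2. These two events are the two halves of a Matteson homologation, a sequence long applied to benzyl and α-benzyloxy boronic esters of C2-symmetric diols with Grignard displacement of the chloride. No ring is closed in this step. The only new stereocentre, C2, is fixed by the (R,R)-DICHED ligand, which decides which chloride leaves, while C3 merely migrates with retention; any (1R)-chloride is expected to be diverted into oxygen migration in the second stage, so the director acts twice. The step needs carbon migration to win over loss of the β-benzyloxy group and over chloride-induced epimerisation of 17, and this is secured because ZnCl2 binds the liberated chloride, benzyloxide is a poor leaving group from a neutral boronic ester, and the electron-rich aryl group migrates readily. Because each ZnCl2 can take up two aryl groups, 16 is charged in more than twofold excess over it.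

**Step 11**
Reactants: 18 (R,R)-DICHED (1S,2S)-3-[2-(allyloxy)-4,6-bis(benzyloxy)phenyl]-2-(benzyloxy)-1-{2,2-diphenyl-7-[(triisopropylsilyl)oxy]-1,3-benzodioxol-5-yl}propylboronate
Product: 19 (1S,2S)-3-[2-(allyloxy)-4,6-bis(benzyloxy)phenyl]-2-(benzyloxy)-1-{2,2-diphenyl-7-[(triisopropylsilyl)oxy]-1,3-benzodioxol-5-yl}propan-1-ol
Conditions: 30% H2O2, aq NaOH, THF, 0 °C to rt
Reagents that add atoms: hydrogen peroxide, OO
Why: Oxidation of a C–B bond with alkaline hydrogen peroxide, in which C2 migrates from boron to oxygen with retention, so the (1S,2S) syn alcohol should be obtained and hydroperoxide attack should outrun β-elimination of the benzyloxy group.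

**Step 12**
Reactants: 19 (1S,2S)-3-[2-(allyloxy)-4,6-bis(benzyloxy)phenyl]-2-(benzyloxy)-1-{2,2-diphenyl-7-[(triisopropylsilyl)oxy]-1,3-benzodioxol-5-yl}propan-1-ol
Product: 20 3,5-bis(benzyloxy)-2-[(2S,3S)-2-(benzyloxy)-3-hydroxy-3-{2,2-diphenyl-7-[(triisopropylsilyl)oxy]-1,3-benzodioxol-5-yl}propyl]phenol
Conditions: Pd(PPh3)4 (5 mol %), morpholine, THF, rt
Reagents that add atoms: none
Why: Tsuji–Trost-type deallylation: zerovalent palladium ionises the aryl allyl ether and morpholine captures the π-allyl unit under neutral conditions that leave the acid-sensitive benzylic alcohol, the silyl ether, the ketal and the benzyl ethers alone.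

**Step 13**
Reactants: 20 3,5-bis(benzyloxy)-2-[(2S,3S)-2-(benzyloxy)-3-hydroxy-3-{2,2-diphenyl-7-[(triisopropylsilyl)oxy]-1,3-benzodioxol-5-yl}propyl]phenol
Product: 21 (2R,3S)-3,5,7-tris(benzyloxy)-2-{2,2-diphenyl-7-[(triisopropylsilyl)oxy]-1,3-benzodioxol-5-yl}chromane
Conditions: PPh3, DIAD, THF (0.01 M), 0 °C to rt
Reagents that add atoms: none
Why: Intramolecular Mitsunobu etherification (6-exo-tet): the only free phenol displaces the oxyphosphonium group at C2 with inversion, (S) to (R), closing ring C as the 2,3-trans isomer, and any leakage through the benzylic cation should also favour the diequatorial trans product while C3 stays untouched.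

**Step 14**
Reactants: 21 (2R,3S)-3,5,7-tris(benzyloxy)-2-{2,2-diphenyl-7-[(triisopropylsilyl)oxy]-1,3-benzodioxol-5-yl}chromane
Product: 22 6-[(2R,3S)-3,5,7-tris(benzyloxy)chroman-2-yl]-2,2-diphenyl-1,3-benzodioxol-4-ol
Conditions: TBAF, AcOH (1:1), THF, 0 °C
Reagents that add atoms: none
Why: Fluoride cleavage of the aryl silyl ether, buffered with acetic acid so that the electron-rich phenoxide is not exposed to base, frees O3′ as the only hydroxyl group in the molecule.

**Step 15**
Reactants: 22 6-[(2R,3S)-3,5,7-tris(benzyloxy)chroman-2-yl]-2,2-diphenyl-1,3-benzodioxol-4-ol; 23 3,4,5-tris(benzyloxy)benzoic acid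
Product: 24 6-[(2R,3S)-3,5,7-tris(benzyloxy)chroman-2-yl]-2,2-diphenyl-1,3-benzodioxol-4-yl 3,4,5-tris(benzyloxy)benzoate
Conditions: DCC, DMAP (cat.), CH2Cl2, 0 °C to rt
Reagents that add atoms: none
Why: Steglich esterification; since O3′–H is the single free hydroxyl group, the galloyl unit can only be placed there.

**Step 16**
Reactants: 24 6-[(2R,3S)-3,5,7-tris(benzyloxy)chroman-2-yl]-2,2-diphenyl-1,3-benzodioxol-4-yl 3,4,5-tris(benzyloxy)benzoate
Product: 25 gallocatechin 3′-O-gallate, (2R,3S)
Conditions: H2 (1 atm), Pd(OH)2/C, THF/MeOH, rt; filtration under argon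
Reagents that add atoms: none
Why: Catalytic hydrogenolysis removes all six benzyl ethers and the diphenylmethylene ketal in one neutral operation, conditions under which the aryl ester, the C2–O1 bond of the chromane and both stereocentres are expected to persist and an acyl shift to O4′ is not promoted.

**Compound list**
1 | 3,5-bis(benzyloxy)phenol | Oc1cc(OCc2ccccc2)cc(OCc2ccccc2)c1 | starting material
2 | 3,5-bis(benzyloxy)-2-iodophenol | Oc1cc(OCc2ccccc2)cc(OCc2ccccc2)c1I | intermediate
3 | 1-(allyloxy)-3,5-bis(benzyloxy)-2-iodobenzene | C=CCOc1cc(OCc2ccccc2)cc(OCc2ccccc2)c1I | intermediate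
4 | dibromomethane | BrCBr | starting material
5 | (1R,2R)-1,2-dicyclohexylethane-1,2-diol, (R,R)-DICHED | O[C@H](C1CCCCC1)[C@H](O)C1CCCCC1 | starting material
6 | diisopropyl (bromomethyl)boronate | BrCB(OC(C)C)OC(C)C | intermediate
7 | (4R,5R)-2-(bromomethyl)-4,5-dicyclohexyl-1,3,2-dioxaborolane | BrCB1O[C@H](C2CCCCC2)[C@@H](C2CCCCC2)O1 | intermediate
8 | [2-(allyloxy)-4,6-bis(benzyloxy)phenyl]lithium | [Li]c1c(OCC=C)cc(OCc2ccccc2)cc1OCc1ccccc1 | intermediate
9 | (4R,5R)-2-[2-(allyloxy)-4,6-bis(benzyloxy)benzyl]-4,5-dicyclohexyl-1,3,2-dioxaborolane | C=CCOc1cc(OCc2ccccc2)cc(OCc2ccccc2)c1CB1O[C@H](C2CCCCC2)[C@@H](C2CCCCC2)O1 | intermediate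
10 | dichloromethane | ClCCl | starting material
11 | (R,R)-DICHED (1S)-2-[2-(allyloxy)-4,6-bis(benzyloxy)phenyl]-1-chloroethylboronate | C=CCOc1cc(OCc2ccccc2)cc(OCc2ccccc2)c1C[C@@H](Cl)B1O[C@H](C2CCCCC2)[C@@H](C2CCCCC2)O1 | intermediate
12 | (R,R)-DICHED (1R)-2-[2-(allyloxy)-4,6-bis(benzyloxy)phenyl]-1-(benzyloxy)ethylboronate | C=CCOc1cc(OCc2ccccc2)cc(OCc2ccccc2)c1C[C@@H](B1O[C@H](C2CCCCC2)[C@@H](C2CCCCC2)O1)OCc1ccccc1 | intermediate
13 | 5-bromobenzene-1,2,3-triol | Oc1cc(Br)cc(O)c1O | starting material
14 | 6-bromo-2,2-diphenyl-1,3-benzodioxol-4-ol | Oc1cc(Br)cc2OC(c3ccccc3)(c3ccccc3)Oc12 | intermediate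
15 | [(6-bromo-2,2-diphenyl-1,3-benzodioxol-4-yl)oxy]triisopropylsilane | CC(C)[Si](C(C)C)(C(C)C)Oc1cc(Br)cc2OC(c3ccccc3)(c3ccccc3)Oc12 | intermediate
16 | {2,2-diphenyl-7-[(triisopropylsilyl)oxy]-1,3-benzodioxol-5-yl}magnesium bromide | CC(C)[Si](C(C)C)(C(C)C)Oc1cc([Mg]Br)cc2OC(c3ccccc3)(c3ccccc3)Oc12 | intermediate
17 | (R,R)-DICHED (1S,2S)-3-[2-(allyloxy)-4,6-bis(benzyloxy)phenyl]-2-(benzyloxy)-1-chloropropylboronate | C=CCOc1cc(OCc2ccccc2)cc(OCc2ccccc2)c1C[C@H](OCc1ccccc1)[C@@H](Cl)B1O[C@H](C2CCCCC2)[C@@H](C2CCCCC2)O1 | intermediate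
18 | (R,R)-DICHED (1S,2S)-3-[2-(allyloxy)-4,6-bis(benzyloxy)phenyl]-2-(benzyloxy)-1-{2,2-diphenyl-7-[(triisopropylsilyl)oxy]-1,3-benzodioxol-5-yl}propylboronate | C=CCOc1cc(OCc2ccccc2)cc(OCc2ccccc2)c1C[C@H](OCc1ccccc1)[C@H](c1cc(O[Si](C(C)C)(C(C)C)C(C)C)c2OC(c3ccccc3)(c3ccccc3)Oc2c1)B1O[C@H](C2CCCCC2)[C@@H](C2CCCCC2)O1 | intermediate
19 | (1S,2S)-3-[2-(allyloxy)-4,6-bis(benzyloxy)phenyl]-2-(benzyloxy)-1-{2,2-diphenyl-7-[(triisopropylsilyl)oxy]-1,3-benzodioxol-5-yl}propan-1-ol | C=CCOc1cc(OCc2ccccc2)cc(OCc2ccccc2)c1C[C@H](OCc1ccccc1)[C@@H](O)c1cc(O[Si](C(C)C)(C(C)C)C(C)C)c2OC(c3ccccc3)(c3ccccc3)Oc2c1 | intermediate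
20 | 3,5-bis(benzyloxy)-2-[(2S,3S)-2-(benzyloxy)-3-hydroxy-3-{2,2-diphenyl-7-[(triisopropylsilyl)oxy]-1,3-benzodioxol-5-yl}propyl]phenol | Oc1cc(OCc2ccccc2)cc(OCc2ccccc2)c1C[C@H](OCc1ccccc1)[C@@H](O)c1cc(O[Si](C(C)C)(C(C)C)C(C)C)c2OC(c3ccccc3)(c3ccccc3)Oc2c1 | intermediate
21 | (2R,3S)-3,5,7-tris(benzyloxy)-2-{2,2-diphenyl-7-[(triisopropylsilyl)oxy]-1,3-benzodioxol-5-yl}chromane | CC(C)[Si](C(C)C)(C(C)C)Oc1cc([C@H]2Oc3cc(OCc4ccccc4)cc(OCc4ccccc4)c3C[C@@H]2OCc2ccccc2)cc2OC(c3ccccc3)(c3ccccc3)Oc12 | intermediate
22 | 6-[(2R,3S)-3,5,7-tris(benzyloxy)chroman-2-yl]-2,2-diphenyl-1,3-benzodioxol-4-ol | Oc1cc([C@H]2Oc3cc(OCc4ccccc4)cc(OCc4ccccc4)c3C[C@@H]2OCc2ccccc2)cc2OC(c3ccccc3)(c3ccccc3)Oc12 | intermediate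
23 | 3,4,5-tris(benzyloxy)benzoic acid | OC(=O)c1cc(OCc2ccccc2)c(OCc2ccccc2)c(OCc2ccccc2)c1 | starting material
24 | 6-[(2R,3S)-3,5,7-tris(benzyloxy)chroman-2-yl]-2,2-diphenyl-1,3-benzodioxol-4-yl 3,4,5-tris(benzyloxy)benzoate | O=C(Oc1cc([C@H]2Oc3cc(OCc4ccccc4)cc(OCc4ccccc4)c3C[C@@H]2OCc2ccccc2)cc2OC(c3ccccc3)(c3ccccc3)Oc12)c1cc(OCc2ccccc2)c(OCc2ccccc2)c(OCc2ccccc2)c1 | intermediate
25 | gallocatechin 3′-O-gallate, (2R,3S) | O=C(Oc1cc([C@H]2Oc3cc(O)cc(O)c3C[C@@H]2O)cc(O)c1O)c1cc(O)c(O)c(O)c1 | target

**Step count**
Total steps: 16.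
Longest linear sequence: 12 steps (1, 2, 4, 5, 6, 10, 11, 12, 13, 14, 15, 16, counted from compound 1). Step 3 and steps 7–9 are side branches.

**Steps most likely to fail**

Step 10.
- What may go wrong: aryl transfer to boron may stall because the zinc salts drain the Grignard reagent. The second ate complex may collapse by β-elimination of benzyloxide. The chloride may epimerise before it is displaced.
- Fallback: it sets out from 12 and comes back at 19. Only the first half of the sequence is run (LiCHCl2, ZnCl2) to reach 17. The crude chloride is oxidised with H2O2 and NaHCO3 in THF/water, which turns the α-chloro boronic ester into (2S)-3-[2-(allyloxy)-4,6-bis(benzyloxy)phenyl]-2-(benzyloxy)propanal F1. Grignard reagent 16 is then added to F1 in CH2Cl2/Et2O at −78 °C after precomplexation with MgBr2·OEt2.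
- What changes: C2 still comes from CH2Cl2, but C2–C1′ now arises from a carbonyl addition. The C2 configuration is set by the five-membered magnesium chelate of the C3 benzyloxy group (Cram chelate model, syn product), which gives 19 directly.

Step 13.
- What may go wrong: the crowded secondary benzylic alcohol may be activated slowly. The oxyphosphonium ion next to the electron-rich ring B may ionise or eliminate, so that inversion fidelity is lost.
- Fallback: it sets out from 20 and comes back at 21, and it makes no compound outside the list (F0). The stereospecific displacement is given up in favour of an acid-catalysed dehydrative cyclisation (catalytic camphorsulfonic acid, 4 Å molecular sieves, dilute CH2Cl2, −20 °C to rt).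
- What changes: the reaction runs through the 4′-oxygen-stabilised benzylic cation. Closure is reversible at C2, so the product ratio is governed by the greater stability of the diequatorial 2,3-trans chromane. C3, which carries the absolute configuration, is not involved.

Step 4.
- What may go wrong: the ortho-allyloxy aryllithium may decay by intramolecular carbolithiation or proton capture. Alternatively, the doubly ortho-substituted nucleophile may bind the hindered boron too slowly.
- Fallback: it sets out from 7 (with 3 as partner) and comes back at 9. Finkelstein exchange (NaI, acetone) gives (4R,5R)-4,5-dicyclohexyl-2-(iodomethyl)-1,3,2-dioxaborolane F2. Zinc dust in THF inserts to give {[(4R,5R)-4,5-dicyclohexyl-1,3,2-dioxaborolan-2-yl]methyl}zinc iodide F3. Negishi coupling of F3 with iodide 3 (Pd(OAc)2, SPhos, THF, 40 °C) then forms C4–C4a.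
- What changes: the bond is made by cross-coupling, without any aryl carbanion.

**Further compounds**
F1 | step 10 | (2S)-3-[2-(allyloxy)-4,6-bis(benzyloxy)phenyl]-2-(benzyloxy)propanal | C=CCOc1cc(OCc2ccccc2)cc(OCc2ccccc2)c1C[C@H](OCc1ccccc1)C=O
F0 | step 13 | none | none
F2 | step 4 | (4R,5R)-4,5-dicyclohexyl-2-(iodomethyl)-1,3,2-dioxaborolane | ICB1O[C@H](C2CCCCC2)[C@@H](C2CCCCC2)O1
F3 | step 4 | {[(4R,5R)-4,5-dicyclohexyl-1,3,2-dioxaborolan-2-yl]methyl}zinc iodide | I[Zn]CB1O[C@H](C2CCCCC2)[C@@H](C2CCCCC2)O1
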